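**Retrosynthetic overview**
1. The aryl C1–C7' bond is cut last. The target then comes from a bicyclic hydroxy-lactol (rings A and B complete, C7' at the aldehyde level) and potassium trifluoro(4-hydroxy-3,5-dimethoxyphenyl)borate, with no protecting group left to remove.
2. Enabling feature: the tertiary C8'–OH sits next to the acetal carbon C7' (O–C7'–C8'–OH in ring B), on the convex face of the cis-fused 3,7-dioxabicyclo[3.3.0]octane. C8' bears no hydrogen, so the lactol cannot enolise, and the hydroxyl can tether boron and pass the aryl group to the ring B oxocarbenium ion from the exo face.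
3. The hydroxy-lactol comes from the hydroxy-lactone. Ring A is opened at O–C9' to give a triol lactone, which comes from an α-methylene lactone by OsO4 dihydroxylation, so C8' is relayed from C8.
4. The C7–C8 bond is cut next. One catalytic asymmetric Nozaki–Hiyama–Kishi allylation of syringaldehyde acetate with 3-(bromomethyl)furan-2(5H)-one sets C7 and C8.
5. Ring order: ring B enters as the butenolide, ring A is closed second, and the second aryl group is attached last.

Key step: step 8

Assumption: lignan numbering is used. C7, C8 and C9 are the benzylic CH, bridgehead CH and OCH2 of the unit without the hydroxyl; C7', C8' and C9' are the benzylic CH, carbinol carbon and OCH2 of the hydroxylated unit. Ring A is O, C7, C8, C8', C9' and ring B is O, C7', C8', C8, C9. The lactol is carried as a mixture of anomers because both give the same oxocarbenium ion.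

Step 1
Reactants: 1 syringaldehyde (4-hydroxy-3,5-dimethoxybenzaldehyde)
Product: 2 4-formyl-2,6-dimethoxyphenyl acetate
Conditions: Ac2O (1.2 equiv), pyridine, CH2Cl2, rt
Reagents that add atoms: acetic anhydride, CC(=O)OC(C)=O
Why: This is a standard O-acetylation of the phenol, and the electron-withdrawing acetate later disfavours ionisation at C7 and is removed in step 6 without a separate operation.

Step 2
Reactants: 3 α-methylene-γ-butyrolactone (3-methylidenedihydrofuran-2(3H)-one)
Product: 5 3-(bromomethyl)furan-2(5H)-one, via dibromide 4 (not isolated)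
Conditions: Br2 (1.05 equiv), CH2Cl2, 0 °C to rt; then Et3N (1.05 equiv), Et2O, 0 °C
Reagents that add atoms: bromine, BrBr
Why: Bromine adds across the exocyclic alkene, and the tertiary α-bromide is then lost with a ring C4 hydrogen in the standard E2 dehydrobromination of α-bromolactones to butenolides, which leaves the primary allylic bromide and no stereocentre.

Step 3
Reactants: 2 4-formyl-2,6-dimethoxyphenyl acetate; 5 3-(bromomethyl)furan-2(5H)-one
Product: 7 4-{(S)-hydroxy[(3R)-4-methylidene-5-oxotetrahydrofuran-3-yl]methyl}-2,6-dimethoxyphenyl acetate (anti adduct, 7S,8R), via TMS ether 6 (not isolated)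
Conditions: CrCl2 (10 mol %), 3,6-diphenyl-1,8-bis(4-isopropyl-4,5-dihydrooxazol-2-yl)-9H-carbazole (12 mol %, antipode chosen for Si-face addition), i-Pr2NEt (30 mol %), Mn powder (2 equiv), TMSCl (1.5 equiv), THF, rt; then 1 M HCl, THF, 0 °C
Reagents that add atoms: none
Why: In this catalytic asymmetric Nozaki–Hiyama–Kishi allylation the allylchromium species from 5 attacks through its γ-carbon (C8) in a closed six-membered chair whose ring-locked E-type alkene geometry gives the anti C7/C8 relationship, the chiral ligand on trivalent chromium selects the Si face of 2 (7S,8R), and TMSCl releases the catalyst while masking O7 against translactonisation.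

Step 4
Reactants: 7 anti α-methylene lactone
Product: 8 4-{(S)-hydroxy[(3R,4S)-4-hydroxy-4-(hydroxymethyl)-5-oxotetrahydrofuran-3-yl]methyl}-2,6-dimethoxyphenyl acetate (7S,8R,8'S)
Conditions: OsO4 (2 mol %), NMO (1.5 equiv), citric acid (0.75 equiv), t-BuOH/H2O 1:1, rt
Reagents that add atoms: N-methylmorpholine N-oxide, C[N+]1([O-])CCOCC1; water, O
Why: The OsO4-catalysed syn-dihydroxylation of the exocyclic 1,1-disubstituted alkene should occur on the lactone face opposite the branched C8 side chain, which sets C8' (S) with its hydroxyl cis to H8 and the new CH2OH cis to the side chain, while the citric acid buffer sustains turnover on the electron-poor alkene and spares the aryl acetate.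

Step 5
Reactants: 8 triol lactone
Product: 10 (1S,5R,6S)-6-(4-acetoxy-3,5-dimethoxyphenyl)-1-hydroxy-3,7-dioxabicyclo[3.3.0]octan-2-one (cis-fused, aryl exo; 7S,8R,8'S), via primary triflate 9 (not isolated)
Conditions: Tf2O (1.05 equiv), 2,6-lutidine (3 equiv), CH2Cl2, −78 to 0 °C
Reagents that add atoms: none
Why: The only primary hydroxyl is triflated selectively at low temperature and is then displaced by the C7 hydroxyl in a 5-exo-tet Williamson-type cycloetherification that closes ring A cis-fused (the only strain-free mode) with retention at C7, because the C7–O bond is never broken and the p-acetoxy group disfavours benzylic ionisation.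

Step 6
Reactants: 10 bicyclic hydroxy-lactone
Product: 11 (1S,5R,6S)-6-(4-hydroxy-3,5-dimethoxyphenyl)-3,7-dioxabicyclo[3.3.0]octane-1,2-diol (hydroxy-lactol, anomeric mixture at C7')
Conditions: i-Bu2AlH (5 equiv), CH2Cl2, −78 °C; aq. potassium sodium tartrate
Reagents that add atoms: none
Why: Diisobutylaluminium hydride reduction of a γ-lactone stops at the stable aluminium lactolate at −78 °C, the excess reagent cleaves the aryl acetate in the same flask, and no stereocentre is at risk because C8' bears no hydrogen.

Step 7
Reactants: 12 2,6-dimethoxy-4-(4,4,5,5-tetramethyl-1,3,2-dioxaborolan-2-yl)phenol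
Product: 13 potassium trifluoro(4-hydroxy-3,5-dimethoxyphenyl)borate
Conditions: KHF2 (4.5 equiv), MeOH/H2O, rt; repeated evaporation from aq. MeOH
Reagents that add atoms: potassium hydrogen difluoride, [K+].[F-].F
Why: This is the standard conversion of a pinacol boronate into the stable trifluoroborate salt, which leaves the free phenol untouched and fixes boron on the ring carbon para to the hydroxyl.

Step 8
Reactants: 11 hydroxy-lactol; 13 potassium trifluoro(4-hydroxy-3,5-dimethoxyphenyl)borate
Product: 15 8-hydroxysyringaresinol, (1S,2R,5R,6S)-2,6-bis(4-hydroxy-3,5-dimethoxyphenyl)-3,7-dioxabicyclo[3.3.0]octan-1-ol, via tethered arylfluoroborinate 14 (not isolated)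
Conditions: 13 (1.5 equiv), BF3·OEt2 (3 equiv), CH2Cl2/MeCN 4:1, −40 to −10 °C; sat. aq. NaHCO3
Reagents that add atoms: none
Why: BF3·OEt2 abstracts fluoride from 13 to give the aryldifluoroborane, which the tertiary C8' hydroxyl of 11 captures as 14; the lactol C7'–OH is then ionised (its oxygen passing to the tethered boron, assisted by BF3) to the ring B oxocarbenium ion, and the aryl group shifts from the now tetracoordinate boron to C7' through a five-membered cyclic transition state with ipso substitution at the carbon that carried boron. The closest known reaction types are the BF3-promoted coupling of potassium aryltrifluoroborates with acetals and furanosyl donors, and the hydroxyl-tethered boronate additions of the Petasis reaction and of 3-hydroxy N-acyliminium ions, which are cis-selective for the same reason. No ring is closed: rings A and B are carried intact and ring B only passes through its oxocarbenium form. The single new stereocentre C7' (R) is controlled twice in the same sense, by delivery from O8' (aryl cis to the hydroxyl) and by the convex face of the cis-fused 3,7-dioxabicyclo[3.3.0]octane, so the aryl group should end exo. The step needs regioselectivity on the arene (C1 rather than the C–H positions ortho and para to the methoxy groups), secured by the C–B bond para to the free phenol within reach of the tether, and it needs chemoselective ionisation of C7'–OH over the benzylic C7–O ether, secured by the much greater lability of the hemiacetal at −40 °C and by the spent boron that stays on O8' after the transfer. Because C8' is fully substituted, the aldehyde-level carbon can neither enolise nor epimerise its neighbour, and the product is the unprotected natural product.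

**Compound list**
1 | syringaldehyde | COc1cc(C=O)cc(OC)c1O | starting material
2 | 4-formyl-2,6-dimethoxyphenyl acetate | COc1cc(C=O)cc(OC)c1OC(C)=O | intermediate
3 | α-methylene-γ-butyrolactone | C=C1CCOC1=O | starting material
4 | 3-bromo-3-(bromomethyl)dihydrofuran-2(3H)-one (racemic, not isolated) | O=C1OCCC1(Br)CBr | intermediate
5 | 3-(bromomethyl)furan-2(5H)-one | O=C1OCC=C1CBr | intermediate
6 | O7-trimethylsilyl ether of 7 (7S,8R, not isolated) | COc1cc([C@@H](O[Si](C)(C)C)[C@H]2COC(=O)C2=C)cc(OC)c1OC(C)=O | intermediate
7 | 4-{(S)-hydroxy[(3R)-4-methylidene-5-oxotetrahydrofuran-3-yl]methyl}-2,6-dimethoxyphenyl acetate | COc1cc([C@@H](O)[C@H]2COC(=O)C2=C)cc(OC)c1OC(C)=O | intermediate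
8 | 4-{(S)-hydroxy[(3R,4S)-4-hydroxy-4-(hydroxymethyl)-5-oxotetrahydrofuran-3-yl]methyl}-2,6-dimethoxyphenyl acetate | COc1cc([C@@H](O)[C@H]2COC(=O)[C@@]2(O)CO)cc(OC)c1OC(C)=O | intermediate
9 | C9' primary triflate of 8 (not isolated) | COc1cc([C@@H](O)[C@H]2COC(=O)[C@@]2(O)COS(=O)(=O)C(F)(F)F)cc(OC)c1OC(C)=O | intermediate
10 | (1S,5R,6S)-6-(4-acetoxy-3,5-dimethoxyphenyl)-1-hydroxy-3,7-dioxabicyclo[3.3.0]octan-2-one | COc1cc([C@H]2OC[C@]3(O)C(=O)OC[C@H]23)cc(OC)c1OC(C)=O | intermediate
11 | (1S,5R,6S)-6-(4-hydroxy-3,5-dimethoxyphenyl)-3,7-dioxabicyclo[3.3.0]octane-1,2-diol (anomeric mixture) | COc1cc([C@H]2OC[C@]3(O)C(O)OC[C@H]23)cc(OC)c1O | intermediate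
12 | 2,6-dimethoxy-4-(4,4,5,5-tetramethyl-1,3,2-dioxaborolan-2-yl)phenol | COc1cc(B2OC(C)(C)C(C)(C)O2)cc(OC)c1O | starting material
13 | potassium trifluoro(4-hydroxy-3,5-dimethoxyphenyl)borate | [K+].COc1cc([B-](F)(F)F)cc(OC)c1O | intermediate
14 | O8'-[fluoro(4-hydroxy-3,5-dimethoxyphenyl)boryl] derivative of 11 (not isolated) | COc1cc([C@H]2OC[C@]3(OB(F)c4cc(OC)c(O)c(OC)c4)C(O)OC[C@H]23)cc(OC)c1O | intermediate
15 | 8-hydroxysyringaresinol (7S,8R,7'R,8'S) | COc1cc([C@H]2OC[C@]3(O)[C@@H](c4cc(OC)c(O)c(OC)c4)OC[C@H]23)cc(OC)c1O | target

**Totals:** 8 steps. The longest linear sequence is 6 steps (step 1 or 2, then steps 3, 4, 5, 6 and 8).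

**Steps most likely to fail**

**Step 8.**
- What may go wrong: the electron-rich aryl donor may protodeboronate before transfer. The Lewis acid may also re-ionise the benzylic C–O bonds, with loss of configuration or a second aryl transfer.
- Fallback: this uses carbanion addition to the open aldehyde instead of oxocarbenium capture, sets out from 11 and comes back at 15.
- An excess of [4-(benzyloxy)-3,5-dimethoxyphenyl]magnesium bromide F1, made from commercial 2-(benzyloxy)-5-bromo-1,3-dimethoxybenzene and Mg in THF, is added at 0 °C.
- The lactol opens to the magnesium alkoxide aldehyde, and chelation between O8' and the carbonyl oxygen directs attack from the less hindered C9' side. This should give the (7'R)-benzylic alcohol F2.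
- Catalytic camphorsulfonic acid in CH2Cl2 at 0 °C closes ring B by attack of the C9 hydroxyl on the benzylic cation in its exo-aryl conformer. This gives the 4'-O-benzyl ether of the target F3.
- Brief hydrogenolysis (H2, Pd/C, EtOAc) returns to 15.

**Step 3.**
- What may go wrong: facial selectivity at the aldehyde may be insufficient with this electron-poor, ring-locked allyl donor. Reductive pinacol coupling of the aldehyde may also compete.
- Fallback: this uses Brønsted-acid-catalysed allylboration instead of organochromium chemistry, sets out from 5 and comes back at 7.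
- Palladium-catalysed borylation (Pd2(dba)3, B2pin2, DMSO, 50 °C) gives 3-[(4,4,5,5-tetramethyl-1,3,2-dioxaborolan-2-yl)methyl]furan-2(5H)-one F4.
- F4 is added to 2 in toluene at −30 °C with 3,3'-bis(2,4,6-triisopropylphenyl)-1,1'-binaphthyl-2,2'-diyl hydrogen phosphate as catalyst (antipode chosen for Si-face addition).
- The addition passes through the same closed chair, so it should again be anti, and aqueous work-up gives 7.

**Step 5.**
- What may go wrong: sulfonylation may occur at the benzylic hydroxyl. The primary triflate may also collapse through the neighbouring tertiary hydroxyl (oxirane closure) instead of closing ring A.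
- Fallback: the polarity is reversed so that C7 becomes the electrophile; this sets out from 8 and comes back at 11.
- NH4OAc-catalysed methanolysis (aq. MeOH, rt) frees the phenol to give the phenolic triol lactone F5.
- Catalytic camphorsulfonic acid in CH2Cl2 at 0 °C ionises the now electron-rich C7 carbinol. The C9' hydroxyl adds to the quinone-methide-type cation in the exo-aryl sense to give the phenolic bicyclic hydroxy-lactone F6.
- i-Bu2AlH at −78 °C then gives 11.

**Further compounds**
F1 | step 8 | [4-(benzyloxy)-3,5-dimethoxyphenyl]magnesium bromide | COc1cc([Mg]Br)cc(OC)c1OCc1ccccc1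
F2 | step 8 | (7S,8R,7'R,8'S) ring-B-opened triol: ring A tetrahydrofuran bearing C7 aryl, C8 CH2OH, C8' OH and C8' CH(OH)(4-benzyloxy-3,5-dimethoxyphenyl) | COc1cc([C@H]2OC[C@](O)([C@H](O)c3cc(OC)c(OCc4ccccc4)c(OC)c3)[C@@H]2CO)cc(OC)c1O
F3 | step 8 | 4'-O-benzyl-8-hydroxysyringaresinol (benzyl on the aryl group at C7') | COc1cc([C@H]2OC[C@]3(O)[C@@H](c4cc(OC)c(OCc5ccccc5)c(OC)c4)OC[C@H]23)cc(OC)c1O
F4 | step 3 | 3-[(4,4,5,5-tetramethyl-1,3,2-dioxaborolan-2-yl)methyl]furan-2(5H)-one | CC1(C)OB(CC2=CCOC2=O)OC1(C)C
F5 | step 5 | (3S,4R)-3-hydroxy-4-[(S)-hydroxy(4-hydroxy-3,5-dimethoxyphenyl)methyl]-3-(hydroxymethyl)dihydrofuran-2(3H)-one | COc1cc([C@@H](O)[C@H]2COC(=O)[C@@]2(O)CO)cc(OC)c1O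
F6 | step 5 | (1S,5R,6S)-1-hydroxy-6-(4-hydroxy-3,5-dimethoxyphenyl)-3,7-dioxabicyclo[3.3.0]octan-2-one | COc1cc([C@H]2OC[C@]3(O)C(=O)OC[C@H]23)cc(OC)c1O
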